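**Retrosynthetic overview**
1. Target ⇐ fully protected precursor by one global deprotection (two silyl ethers, one acetonide).
2. (E)-trisubstituted side-chain alkene ⇐ 1,1-dichloroalkene: trans-selective Negishi alkylation with a C5 alkylzinc carrying the bought terminal carbinol centre, then methylation with retention.
3. Dihydrofuran ring ⇐ oxidative [3+2] cycloaddition of a cyclic 1,3-dione with the vinyl group of an (S)-linalool-derived alkene; C3a–C3 and O1–C2 form in one operation, and C2 is created next to the bought tertiary carbinol.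
4. Cyclohexane-1,3-dione ring ⇐ intramolecular Claisen ring expansion of (R)-solerone, made from (R)-5-oxotetrahydrofuran-2-carboxylic acid (ring C5–O bought).
5. Order of ring formation: carbocycle first (step 2), dihydrofuran second (step 9).

Assumption: (S)-(+)-linalool, (R)-5-oxotetrahydrofuran-2-carboxylic acid and (R)-α-hydroxy-γ-butyrolactone are bought in high enantiomeric purity.

**Route**

Step 1
Reactants: 1 (2R)-5-oxooxolane-2-carboxylic acid
Product: 3 (5R)-5-acetyloxolan-2-one, via acid chloride 2 (not isolated)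
Conditions: (COCl)2, DMF (cat.), CH2Cl2, 0 °C to rt; evaporate; MeMgBr (1.05 equiv), Fe(acac)3 (3 mol %), THF, −78 °C
Reagents that add atoms: methylmagnesium bromide, C[Mg]Br
Why: Acid chloride formation followed by Fe(acac)3-catalysed acylation of the Grignard reagent (Fürstner ketone synthesis) stops at the methyl ketone and leaves the lactone intact at −78 °C, and the bought stereocentre (later ring C5 of the target) is carried through without any bond to it being broken.

Step 2
Reactants: 3 (5R)-5-acetyloxolan-2-one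
Product: 6 (4R)-4-[(tert-butyldimethylsilyl)oxy]cyclohexane-1,3-dione, via dilithium dianion 4 (not isolated), via bis-silyl ether 5 (not isolated)
Conditions: LiN(SiMe3)2 (2.3 equiv), THF, −78 to 0 °C; TBSCl (2.4 equiv), DMPU, 0 °C to rt; 1 M aq. citric acid, rt
Reagents that add atoms: tert-butyldimethylsilyl chloride, CC(C)(C)[Si](C)(C)Cl
Why: Kinetic deprotonation at the acetyl CH3 and intramolecular Claisen (Dieckmann-type) acylation on the lactone carbonyl through a 7-oxabicyclo[2.2.1]heptane tetrahedral intermediate opens the lactone into the six-membered 1,3-dione dianion, which is O-silylated twice, the vinylogous silyl ester being hydrolysed on work-up while the secondary TBS ether stays; the stereocentre is not enolised because the carbonyl next to it is part of the dione enolate.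

Step 3
Reactants: 7 (3S)-3,7-dimethylocta-1,6-dien-3-ol [(S)-linalool]
Product: 8 triethyl{[(3S)-3,7-dimethylocta-1,6-dien-3-yl]oxy}silane
Conditions: TESOTf, 2,6-lutidine, CH2Cl2, −78 to 0 °C
Reagents that add atoms: triethylsilyl trifluoromethanesulfonate, CC[Si](CC)(CC)OS(=O)(=O)C(F)(F)F
Why: Silylation of the tertiary allylic alcohol with the silyl triflate masks the OH against lactol formation and later oxidation without touching the bought (S) centre.

Step 4
Reactants: 8 triethyl{[(3S)-3,7-dimethylocta-1,6-dien-3-yl]oxy}silane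
Product: 10 (4S)-4-methyl-4-[(triethylsilyl)oxy]hex-5-enal, via ozonide 9 (not isolated)
Conditions: O3 (1.0 equiv), CH2Cl2, −78 °C; Me2S, −78 °C to rt
Reagents that add atoms: ozone, [O-][O+]=O
Why: Chemoselective ozonolysis, in which the electron-rich trisubstituted alkene is cleaved far faster than the monosubstituted vinyl group flanked by the silyloxy quaternary carbon, followed by reductive work-up of the ozonide to the aldehyde.

Step 5
Reactants: 10 (4S)-4-methyl-4-[(triethylsilyl)oxy]hex-5-enal
Product: 11 triethyl{[(3S)-7,7-dichloro-3-methylhepta-1,6-dien-3-yl]oxy}silane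
Conditions: BrCCl3, PPh3, MeCN, 0 °C to rt
Reagents that add atoms: bromotrichloromethane, ClC(Cl)(Cl)Br
Why: Wittig-type (Ramirez) dichloro-olefination with Ph3P=CCl2 made in situ converts the aldehyde into a 1,1-dichloroalkene, an electron-poor placeholder for the trisubstituted alkene that is inert in the oxidative cycloaddition.

Step 6
Reactants: 12 (3R)-3-hydroxyoxolan-2-one [(R)-α-hydroxy-γ-butyrolactone]
Product: 13 (3R)-4-methylpentane-1,3,4-triol
Conditions: MeMgBr (3.5 equiv), THF, 0 °C to rt; aq. NH4Cl
Reagents that add atoms: methylmagnesium bromide, C[Mg]Br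
Why: Double Grignard addition to the lactone carbonyl (one further equivalent is consumed by the OH) builds the tertiary carbinol, while the bought secondary carbinol centre is not involved.

Step 7
Reactants: 13 (3R)-4-methylpentane-1,3,4-triol
Product: 14 2-[(4R)-2,2,5,5-tetramethyl-1,3-dioxolan-4-yl]ethan-1-ol
Conditions: 2,2-dimethoxypropane, TsOH·H2O (cat.), acetone, rt, 16 h
Reagents that add atoms: 2,2-dimethoxypropane, COC(C)(C)OC
Why: Acetalisation under equilibrating conditions gives the five-membered 1,3-dioxolane across the secondary/tertiary 1,2-diol in preference to the six-membered 1,3-dioxane with an axial methyl group, leaving the primary OH free.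

Step 8
Reactants: 14 2-[(4R)-2,2,5,5-tetramethyl-1,3-dioxolan-4-yl]ethan-1-ol
Product: 15 (4R)-4-(2-iodoethyl)-2,2,5,5-tetramethyl-1,3-dioxolane
Conditions: I2, PPh3, imidazole, CH2Cl2, 0 °C
Reagents that add atoms: iodine, [I][I]
Why: Appel iodination converts the primary alcohol into the iodide by SN2 displacement far from the stereocentre.

Step 9
Reactants: 6 (4R)-4-[(tert-butyldimethylsilyl)oxy]cyclohexane-1,3-dione; 11 triethyl{[(3S)-7,7-dichloro-3-methylhepta-1,6-dien-3-yl]oxy}silane
Product: 16 (2S,5R)-5-[(tert-butyldimethylsilyl)oxy]-2-[(2S)-6,6-dichloro-2-[(triethylsilyl)oxy]hex-5-en-2-yl]-3,5,6,7-tetrahydro-1-benzofuran-4(2H)-one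
Conditions: (NH4)2Ce(NO3)6 (2.2 equiv), NaHCO3 (4 equiv), 11 (3 equiv, excess recovered), MeCN, 0 °C, 30 min; chromatography
Reagents that add atoms: none
Why: Oxidative formal [3+2] cycloaddition, in which one-electron oxidation of the dione enol by tetravalent cerium gives an electrophilic radical that adds only to the terminal CH2 of the vinyl group (the dichloroalkene is electron-poor) and oxidative closure through the more electron-rich carbonyl oxygen remote from the OTBS group gives the 2-substituted dihydrofuran; C2 is created under 1,2-induction from the adjacent bought silyloxy quaternary centre, whose facial bias is small and of uncertain sense, so the (2S) product 16 is separated from its C2 epimer by chromatography.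

Step 10
Reactants: 16 (2S,5R)-5-[(tert-butyldimethylsilyl)oxy]-2-[(2S)-6,6-dichloro-2-[(triethylsilyl)oxy]hex-5-en-2-yl]-3,5,6,7-tetrahydro-1-benzofuran-4(2H)-one; 15 (4R)-4-(2-iodoethyl)-2,2,5,5-tetramethyl-1,3-dioxolane
Product: 19 (2S,5R)-5-[(tert-butyldimethylsilyl)oxy]-2-[(2S,5E)-6-methyl-8-[(4R)-2,2,5,5-tetramethyl-1,3-dioxolan-4-yl]-2-[(triethylsilyl)oxy]oct-5-en-2-yl]-3,5,6,7-tetrahydro-1-benzofuran-4(2H)-one, via alkylzinc iodide 17 (not isolated), via chloroalkene 18 (not isolated)
Conditions: 15 (1.2 equiv), Zn dust, LiCl, THF, 40 °C; then 16, PdCl2(DPEphos) (5 mol %), THF/DMF, 50 °C; then Me2Zn (4 equiv), Pd(P(t-Bu)3)2 (5 mol %), 60 °C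
Reagents that add atoms: dimethylzinc, C[Zn]C
Why: Zn insertion gives the γ-alkoxy alkylzinc iodide, PdCl2(DPEphos)-catalysed Negishi coupling replaces only the less hindered chlorine trans to the chain, and Pd(P(t-Bu)3)2-catalysed methylation of the remaining alkenyl chloride with Me2Zn proceeds with retention, which fixes the (E)-trisubstituted alkene, while organozinc reagents do not add to the ketone or the vinylogous ester.

Step 11
Reactants: 19 (2S,5R)-5-[(tert-butyldimethylsilyl)oxy]-2-[(2S,5E)-6-methyl-8-[(4R)-2,2,5,5-tetramethyl-1,3-dioxolan-4-yl]-2-[(triethylsilyl)oxy]oct-5-en-2-yl]-3,5,6,7-tetrahydro-1-benzofuran-4(2H)-one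
Product: 20 (2S,5R)-5-hydroxy-2-[(2S,5E,9R)-2,9,10-trihydroxy-6,10-dimethylundec-5-en-2-yl]-3,5,6,7-tetrahydro-1-benzofuran-4(2H)-one
Conditions: 48% aq. HF, MeCN, 0 °C to rt
Reagents that add atoms: none
Why: Global deprotection, in which fluoride cleaves both silyl ethers and the aqueous acid hydrolyses the acetonide in one pot under conditions mild enough for the vinylogous ester, the tertiary alcohol and the trisubstituted alkene, with no stereocentre touched.

**Compound list**
1 | (2R)-5-oxooxolane-2-carboxylic acid | OC(=O)[C@H]1CCC(=O)O1 | starting material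
2 | (2R)-5-oxooxolane-2-carbonyl chloride | ClC(=O)[C@H]1CCC(=O)O1 | intermediate
3 | (5R)-5-acetyloxolan-2-one [(R)-solerone] | CC(=O)[C@H]1CCC(=O)O1 | intermediate
4 | dilithium salt (4-alkoxide and dione enolate) of (4R)-4-hydroxycyclohexane-1,3-dione | [Li+].[Li+].[O-]C1=CC(=O)CC[C@H]1[O-] | intermediate
5 | (4R)-3,4-bis[(tert-butyldimethylsilyl)oxy]cyclohex-2-en-1-one (one of two enol-silyl regioisomers, both give 6) | CC(C)(C)[Si](C)(C)OC1=CC(=O)CC[C@H]1O[Si](C)(C)C(C)(C)C | intermediate
6 | (4R)-4-[(tert-butyldimethylsilyl)oxy]cyclohexane-1,3-dione | O=C1CC(=O)CC[C@H]1O[Si](C)(C)C(C)(C)C | intermediate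
7 | (3S)-3,7-dimethylocta-1,6-dien-3-ol [(S)-linalool] | C=C[C@@](C)(O)CCC=C(C)C | starting material
8 | triethyl{[(3S)-3,7-dimethylocta-1,6-dien-3-yl]oxy}silane | C=C[C@@](C)(O[Si](CC)(CC)CC)CCC=C(C)C | intermediate
9 | triethyl{[(3S)-5-(5,5-dimethyl-1,2,4-trioxolan-3-yl)-3-methylpent-1-en-3-yl]oxy}silane (ozonide, mixture at the trioxolane carbon) | C=C[C@@](C)(O[Si](CC)(CC)CC)CCC1OOC(C)(C)O1 | intermediate
10 | (4S)-4-methyl-4-[(triethylsilyl)oxy]hex-5-enal | C=C[C@@](C)(O[Si](CC)(CC)CC)CCC=O | intermediate
11 | triethyl{[(3S)-7,7-dichloro-3-methylhepta-1,6-dien-3-yl]oxy}silane | C=C[C@@](C)(O[Si](CC)(CC)CC)CCC=C(Cl)Cl | intermediate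
12 | (3R)-3-hydroxyoxolan-2-one [(R)-α-hydroxy-γ-butyrolactone] | O[C@@H]1CCOC1=O | starting material
13 | (3R)-4-methylpentane-1,3,4-triol | OCC[C@@H](O)C(C)(C)O | intermediate
14 | 2-[(4R)-2,2,5,5-tetramethyl-1,3-dioxolan-4-yl]ethan-1-ol | OCC[C@H]1OC(C)(C)OC1(C)C | intermediate
15 | (4R)-4-(2-iodoethyl)-2,2,5,5-tetramethyl-1,3-dioxolane | ICC[C@H]1OC(C)(C)OC1(C)C | intermediate
16 | (2S,5R)-5-[(tert-butyldimethylsilyl)oxy]-2-[(2S)-6,6-dichloro-2-[(triethylsilyl)oxy]hex-5-en-2-yl]-3,5,6,7-tetrahydro-1-benzofuran-4(2H)-one | ClC(Cl)=CCC[C@](C)(O[Si](CC)(CC)CC)[C@@H]1CC2=C(CC[C@@H](O[Si](C)(C)C(C)(C)C)C2=O)O1 | intermediate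
17 | {2-[(4R)-2,2,5,5-tetramethyl-1,3-dioxolan-4-yl]ethyl}zinc iodide | I[Zn]CC[C@H]1OC(C)(C)OC1(C)C | intermediate
18 | (2S,5R)-5-[(tert-butyldimethylsilyl)oxy]-2-[(2S,5Z)-6-chloro-8-[(4R)-2,2,5,5-tetramethyl-1,3-dioxolan-4-yl]-2-[(triethylsilyl)oxy]oct-5-en-2-yl]-3,5,6,7-tetrahydro-1-benzofuran-4(2H)-one | Cl/C(=C\CC[C@](C)(O[Si](CC)(CC)CC)[C@@H]1CC2=C(CC[C@@H](O[Si](C)(C)C(C)(C)C)C2=O)O1)CC[C@H]1OC(C)(C)OC1(C)C | intermediate
19 | (2S,5R)-5-[(tert-butyldimethylsilyl)oxy]-2-[(2S,5E)-6-methyl-8-[(4R)-2,2,5,5-tetramethyl-1,3-dioxolan-4-yl]-2-[(triethylsilyl)oxy]oct-5-en-2-yl]-3,5,6,7-tetrahydro-1-benzofuran-4(2H)-one | C/C(=C\CC[C@](C)(O[Si](CC)(CC)CC)[C@@H]1CC2=C(CC[C@@H](O[Si](C)(C)C(C)(C)C)C2=O)O1)CC[C@H]1OC(C)(C)OC1(C)C | intermediate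
20 | (2S,5R)-5-hydroxy-2-[(2S,5E,9R)-2,9,10-trihydroxy-6,10-dimethylundec-5-en-2-yl]-3,5,6,7-tetrahydro-1-benzofuran-4(2H)-one | C/C(=C\CC[C@](C)(O)[C@@H]1CC2=C(CC[C@@H](O)C2=O)O1)CC[C@@H](O)C(C)(C)O | target

**Totals**
Total step count: 11. Longest linear sequence: 6 steps (7 → 8 → 10 → 11 → 16 → 19 → 20; steps 3, 4, 5, 9, 10, 11).

**Three steps most likely to fail**

Step 9 (oxidative cycloaddition). The hindered vinyl group is only moderately reactive toward the dione radical, and both silyl ethers must survive (NH4)2Ce(NO3)6. Closure through the other carbonyl oxygen would give a regioisomer. Facial selectivity at C2 is low, so the yield of pure 16 after separation from its C2 epimer may be poor. The fallback replaces the one-electron oxidation by a metal-carbenoid cycloaddition and sets out from 6. Regitz diazo transfer (4-acetamidobenzenesulfonyl azide, Et3N, MeCN, 0 °C to rt) gives (4R)-4-[(tert-butyldimethylsilyl)oxy]-2-diazocyclohexane-1,3-dione F1. F1 is decomposed with Rh2(OAc)4 (2 mol %) in fluorobenzene at 80 °C by slow addition to excess 11. The electrophilic carbenoid attacks the terminal CH2 and the enolate oxygen closes on the substituted carbon under neutral, non-oxidising conditions. The C2 epimers are again separated, and the route is rejoined at 16.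

Step 2 (lactone-to-dione Claisen through a bridged intermediate). The bridged tetrahedral intermediate may form slowly, so that intermolecular condensation or enolisation at the α-alkoxy methine (erosion of ee) competes. The fallback opens the lactone first and sets out from 3. Methanolysis (K2CO3, MeOH, 0 °C, short contact) gives methyl (4R)-4-hydroxy-5-oxohexanoate F2. Silylation (TBSCl, imidazole, DMF) gives methyl (4R)-4-[(tert-butyldimethylsilyl)oxy]-5-oxohexanoate F3. A conventional unstrained Dieckmann-type condensation of F3 (KOtBu, THF, 0 °C, acidic work-up) then closes the six-membered ring, and the route is rejoined at 6.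

Step 10 (one-pot double Negishi coupling on the functionalised core). Residual alkylzinc 17 can compete with Me2Zn once the more active Pd(P(t-Bu)3)2 is present, and the core is exposed to two hot coupling stages. The fallback changes the order of bond formation and sets out from 11. Trans-selective monoalkylation of 11 with 17 (PdCl2(DPEphos), THF/DMF, 50 °C) is done before the annulation and gives triethyl{[(3S,6Z)-7-chloro-3-methyl-9-[(4R)-2,2,5,5-tetramethyl-1,3-dioxolan-4-yl]nona-1,6-dien-3-yl]oxy}silane F4, in which the chloroalkene is still electron-poor. F4 is then taken through the oxidative cycloaddition with 6 under the conditions of step 9, which rejoins the route at 18, now isolated and purified. The methyl group is introduced last by Suzuki–Miyaura coupling (trimethylboroxine, Pd(OAc)2, SPhos, K3PO4, dioxane/H2O, 80 °C) with retention to give 19.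

Further compounds
F1 | step 9 | (4R)-4-[(tert-butyldimethylsilyl)oxy]-2-diazocyclohexane-1,3-dione | O=C1C(=[N+]=[N-])C(=O)CC[C@H]1O[Si](C)(C)C(C)(C)C
F2 | step 2 | methyl (4R)-4-hydroxy-5-oxohexanoate | COC(=O)CC[C@@H](O)C(C)=O
F3 | step 2 | methyl (4R)-4-[(tert-butyldimethylsilyl)oxy]-5-oxohexanoate | COC(=O)CC[C@@H](O[Si](C)(C)C(C)(C)C)C(C)=O
F4 | step 10 | triethyl{[(3S,6Z)-7-chloro-3-methyl-9-[(4R)-2,2,5,5-tetramethyl-1,3-dioxolan-4-yl]nona-1,6-dien-3-yl]oxy}silane | C=C[C@@](C)(O[Si](CC)(CC)CC)CC/C=C(\Cl)CC[C@H]1OC(C)(C)OC1(C)C
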